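The target is cut at the benzylic CH2–aryl bond into an aryl triflate and an epoxy propargyl ether. Everything rests on the dihydrofuran ring O1–C2–C3–C3a–C7a of the benzofuran: its C3 carries a one-carbon branch and the ring A carbon C3a, the signature of a contracted chroman-4-one. A (2S)-flavanone (ring A: 5-OMe, 7-OTf) undergoes an oxidative 1,2-aryl shift with PhI(OAc)2, so that the six-membered pyranone ring shrinks to the five-membered ring, C4 is extruded as the ester (later CH2OH) and C3 is set trans to C2 in one operation. Sonogashira union, a Cp2TiCl radical cyclisation to the oxolane and a final hydrogenation/debenzylation complete the route.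

Key step: step 4

Assumptions (remarks on the chemistry):
- The facial sense of the PyOx–palladium conjugate addition to chromones is taken to follow that on cyclic enones, so the (R)-ligand is assigned to the (2S)-flavanone; should the opposite sense be found, the (S)-ligand is used with no other change.
- Compounds 16 and 17 are expected as alkene isomer mixtures (Z expected to predominate). Both isomers converge in step 11, so their SMILES are written without alkene geometry.
- Compounds 1, 5 and 11 are taken as catalogue materials.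

Step 1
Reactants: 1 1-(2,4-dihydroxy-6-methoxyphenyl)ethan-1-one
Product: 3 7-hydroxy-5-methoxy-4H-chromen-4-one, via chromenylium perchlorate 2 (not isolated)
Conditions: HC(OEt)3, 70% HClO4, rt; then H2O, 100 °C
Reagents that add atoms: triethyl orthoformate, CCOC(OCC)OCC
Why: Acid-promoted condensation of the orthoformate with the acetyl methyl group and the chelated 2-OH closes the 4-ethoxychromenylium salt 2, which hot water hydrolyses to the chromone (orthoformate chromone synthesis); the 4-OH is a spectator and becomes the 7-OH.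

Step 2
Reactants: 3 7-hydroxy-5-methoxy-4H-chromen-4-one
Product: 4 5-methoxy-4-oxo-4H-chromen-7-yl trifluoromethanesulfonate
Conditions: Tf2O, pyridine, CH2Cl2, 0 °C
Reagents that add atoms: triflic anhydride, O=S(=O)(C(F)(F)F)OS(=O)(=O)C(F)(F)F
Why: O-sulfonylation of the only phenol installs a cross-coupling handle that is inert to acid, to trivalent iodine and to divalent palladium.

Step 3
Reactants: 4 5-methoxy-4-oxo-4H-chromen-7-yl trifluoromethanesulfonate; 5 [4-(benzyloxy)-3-methoxyphenyl]boronic acid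
Product: 6 (2S)-2-[4-(benzyloxy)-3-methoxyphenyl]-5-methoxy-4-oxo-3,4-dihydro-2H-chromen-7-yl trifluoromethanesulfonate
Conditions: Pd(OCOCF3)2 (5 mol%), (R)-t-BuPyOx (6 mol%), NH4PF6 (30 mol%), H2O (5 equiv), ClCH2CH2Cl, 60 °C
Reagents that add atoms: none
Why: Hayashi–Miyaura-type asymmetric conjugate addition under cationic divalent palladium (aryl transfer from boron, insertion of the chromone C2=C3 bond, protonolysis of the palladium enolate), in which the chiral PyOx ligand fixes the face of aryl delivery and so sets C2 as (S); no zerovalent palladium is involved, so the aryl triflate should survive.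

Step 4
Reactants: 6 (2S)-2-[4-(benzyloxy)-3-methoxyphenyl]-5-methoxy-4-oxo-3,4-dihydro-2H-chromen-7-yl trifluoromethanesulfonate
Product: 10 methyl (2S,3S)-2-[4-(benzyloxy)-3-methoxyphenyl]-4-methoxy-6-(trifluoromethanesulfonyloxy)-2,3-dihydro-1-benzofuran-3-carboxylate, via enol ether 7 (not isolated), via iodanyl ketal 8 (not isolated), via orthoester 9 (not isolated)
Conditions: PhI(OAc)2 (1.3 equiv), conc. H2SO4, HC(OMe)3, rt; then H2O
Reagents that add atoms: trimethyl orthoformate, COC(OC)OC; water, O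
Why: Acid and HC(OMe)3 convert the ketone into enol ether 7; electrophilic trivalent iodine adds to C3 anti to the C2 aryl group and methanol caps C4, giving the trans-diequatorial iodanyl ketal 8. In 8 the C3–I bond is antiperiplanar to the ring bond C4–C4a, so ring A carbon C4a shifts from C4 to C3 with inversion as PhI leaves, and the resulting dimethoxycarbenium ion is trapped as orthoester 9, which is hydrolysed to the ester on work-up. The closest known reaction type is the oxidative ring contraction of flavanones to trans-2-aryl-2,3-dihydrobenzofuran-3-carboxylates (a semipinacol-type 1,2-aryl shift). The five-membered ring closes by ipso attack of C4a on C3 through a spiro phenonium bridge (3-exo-tet displacement of iodobenzene), followed by cleavage of C4a–C4. The new C3 centre is controlled by the C2 centre (iodane anti to aryl, then inversion, gives trans, which is also the thermodynamic epimer), while C2 itself is not touched. The step needs ring A to migrate rather than the C2 aryl ring (isoflavone) or hydrogen (flavone): the equatorial C–I bond aligns only with C4–C4a, and the two ortho oxygens of ring A (5-OMe and O1) stabilise the bridged cation although the triflate is para.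

Step 5
Reactants: 11 3-(benzyloxy)-4-methoxybenzaldehyde
Product: 12 rac-1-[3-(benzyloxy)-4-methoxyphenyl]prop-2-en-1-ol
Conditions: CH2=CHMgBr, THF, 0 °C; aq. NH4Cl
Reagents that add atoms: vinylmagnesium bromide, C=C[Mg]Br
Why: Grignard addition to the aldehyde gives the racemic vinyl carbinol needed for the resolution.

Step 6
Reactants: 12 rac-1-[3-(benzyloxy)-4-methoxyphenyl]prop-2-en-1-ol
Product: 13 (S)-[3-(benzyloxy)-4-methoxyphenyl][(2R)-oxiran-2-yl]methanol
Conditions: Ti(OiPr)4 (0.2 equiv), L-(+)-DIPT (0.25 equiv), t-BuOOH (0.5 equiv), 4 Å MS, CH2Cl2, −20 °C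
Reagents that add atoms: tert-butyl hydroperoxide, CC(C)(C)OO
Why: Sharpless kinetic resolution: with L-(+)-DIPT the (R)-carbinol should be epoxidised far faster than its antipode and gives the erythro epoxy alcohol (reagent control; the carbinol centre becomes C2 of the oxolane), while the (S)-enantiomer of 12 stays behind as allylic alcohol and is separated.

Step 7
Reactants: 13 (S)-[3-(benzyloxy)-4-methoxyphenyl][(2R)-oxiran-2-yl]methanol
Product: 14 (2R)-2-[(S)-[3-(benzyloxy)-4-methoxyphenyl](prop-2-yn-1-yloxy)methyl]oxirane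
Conditions: propargyl bromide, NaH, n-Bu4NI (cat.), THF–DMF, −20 to 0 °C (bromide present before the base)
Reagents that add atoms: propargyl bromide, C#CCBr
Why: Williamson etherification of the sodium alkoxide with the reactive propargylic bromide at low temperature should outrun Payne rearrangement and leaves both stereocentres untouched.

Step 8
Reactants: 10 methyl (2S,3S)-2-[4-(benzyloxy)-3-methoxyphenyl]-4-methoxy-6-(trifluoromethanesulfonyloxy)-2,3-dihydro-1-benzofuran-3-carboxylate; 14 (2R)-2-[(S)-[3-(benzyloxy)-4-methoxyphenyl](prop-2-yn-1-yloxy)methyl]oxirane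
Product: 15 methyl (2S,3S)-2-[4-(benzyloxy)-3-methoxyphenyl]-6-{3-[(S)-[3-(benzyloxy)-4-methoxyphenyl][(2R)-oxiran-2-yl]methoxy]prop-1-yn-1-yl}-4-methoxy-2,3-dihydro-1-benzofuran-3-carboxylate
Conditions: PdCl2(PPh3)2 (5 mol%), CuI (10 mol%), Et3N, DMF, 60 °C, degassed
Reagents that add atoms: none
Why: Sonogashira coupling of the aryl triflate with the terminal alkyne joins the two fragments; the epoxide, the ester (its α-hydrogen is not removed by Et3N) and the benzyl ethers should be inert under these conditions.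

Step 9
Reactants: 15 methyl (2S,3S)-2-[4-(benzyloxy)-3-methoxyphenyl]-6-{3-[(S)-[3-(benzyloxy)-4-methoxyphenyl][(2R)-oxiran-2-yl]methoxy]prop-1-yn-1-yl}-4-methoxy-2,3-dihydro-1-benzofuran-3-carboxylate
Product: 16 methyl (2S,3S)-2-[4-(benzyloxy)-3-methoxyphenyl]-6-{[(4S,5R)-5-[3-(benzyloxy)-4-methoxyphenyl]-4-(hydroxymethyl)oxolan-3-ylidene]methyl}-4-methoxy-2,3-dihydro-1-benzofuran-3-carboxylate
Conditions: Cp2TiCl2 (2.5 equiv), Zn dust, THF, rt; then aq. NaH2PO4
Reagents that add atoms: none
Why: Cp2TiCl (trivalent titanium, formed in the flask) opens the epoxide by single-electron transfer to the secondary β-titanoxy radical, which closes 5-exo-dig onto the aryl alkyne through a chair-like transition state with the C5 aryl group pseudo-equatorial, so the hydroxymethyl centre is set trans to it by substrate control (the old oxirane stereocentre is erased and re-set), and the vinyl radical is then reduced and protonated (reductive epoxide-opening radical cyclisation).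

Step 10
Reactants: 16 methyl (2S,3S)-2-[4-(benzyloxy)-3-methoxyphenyl]-6-{[(4S,5R)-5-[3-(benzyloxy)-4-methoxyphenyl]-4-(hydroxymethyl)oxolan-3-ylidene]methyl}-4-methoxy-2,3-dihydro-1-benzofuran-3-carboxylate
Product: 17 [(2S,3R)-2-[4-(benzyloxy)-3-methoxyphenyl]-6-{[(4S,5R)-5-[3-(benzyloxy)-4-methoxyphenyl]-4-(hydroxymethyl)oxolan-3-ylidene]methyl}-4-methoxy-2,3-dihydro-1-benzofuran-3-yl]methanol
Conditions: LiAlH4, THF, 0 °C; aq. NaOH work-up
Reagents that add atoms: none
Why: Hydride reduction of the methyl ester to the primary alcohol is faster than any deprotonation at C3, so the β-aryloxy ester should not ring-open and no stereocentre is touched (the C3 descriptor changes from S to R only through the priority rules).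

Step 11
Reactants: 17 [(2S,3R)-2-[4-(benzyloxy)-3-methoxyphenyl]-6-{[(4S,5R)-5-[3-(benzyloxy)-4-methoxyphenyl]-4-(hydroxymethyl)oxolan-3-ylidene]methyl}-4-methoxy-2,3-dihydro-1-benzofuran-3-yl]methanol
Product: 18 [(2S,3R)-6-{[(3S,4S,5R)-5-(3-hydroxy-4-methoxyphenyl)-4-(hydroxymethyl)oxolan-3-yl]methyl}-2-(4-hydroxy-3-methoxyphenyl)-4-methoxy-2,3-dihydro-1-benzofuran-3-yl]methanol
Conditions: H2 (1 atm), 10% Pd/C, EtOAc–EtOH, rt
Reagents that add atoms: none
Why: Heterogeneous hydrogenation should add hydrogen to the exocyclic alkene from the face opposite to the neighbouring hydroxymethyl group, placing the arylmethyl group cis to it (substrate control, sets the last centre as S), and the same operation hydrogenolyses both benzyl ethers.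

Compound list
1 | 1-(2,4-dihydroxy-6-methoxyphenyl)ethan-1-one | CC(=O)c1c(O)cc(O)cc1OC | starting material
2 | 4-ethoxy-7-hydroxy-5-methoxychromenylium perchlorate | CCOc1cc[o+]c2cc(O)cc(OC)c12.[O-]Cl(=O)(=O)=O | intermediate
3 | 7-hydroxy-5-methoxy-4H-chromen-4-one | COc1cc(O)cc2occc(=O)c12 | intermediate
4 | 5-methoxy-4-oxo-4H-chromen-7-yl trifluoromethanesulfonate | COc1cc(OS(=O)(=O)C(F)(F)F)cc2occc(=O)c12 | intermediate
5 | [4-(benzyloxy)-3-methoxyphenyl]boronic acid | COc1cc(B(O)O)ccc1OCc1ccccc1 | starting material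
6 | (2S)-2-[4-(benzyloxy)-3-methoxyphenyl]-5-methoxy-4-oxo-3,4-dihydro-2H-chromen-7-yl trifluoromethanesulfonate (the (2S)-flavanone) | COc1cc(OS(=O)(=O)C(F)(F)F)cc2O[C@H](c3ccc(OCc4ccccc4)c(OC)c3)CC(=O)c12 | intermediate
7 | (2S)-2-[4-(benzyloxy)-3-methoxyphenyl]-4,5-dimethoxy-2H-chromen-7-yl trifluoromethanesulfonate (enol ether) | COc1cc(OS(=O)(=O)C(F)(F)F)cc2O[C@H](c3ccc(OCc4ccccc4)c(OC)c3)C=C(OC)c12 | intermediate
8 | (2R,3R)-3-[acetoxy(phenyl)-λ3-iodanyl]-2-[4-(benzyloxy)-3-methoxyphenyl]-4,4,5-trimethoxy-3,4-dihydro-2H-chromen-7-yl trifluoromethanesulfonate (iodane trans to the C2 aryl group) | COc1cc(OS(=O)(=O)C(F)(F)F)cc2O[C@H](c3ccc(OCc4ccccc4)c(OC)c3)[C@@H](I(OC(C)=O)c3ccccc3)C(OC)(OC)c12 | intermediate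
9 | (2S,3S)-2-[4-(benzyloxy)-3-methoxyphenyl]-4-methoxy-3-(trimethoxymethyl)-2,3-dihydro-1-benzofuran-6-yl trifluoromethanesulfonate (orthoester, 2,3-trans) | COc1cc(OS(=O)(=O)C(F)(F)F)cc2O[C@H](c3ccc(OCc4ccccc4)c(OC)c3)[C@@H](C(OC)(OC)OC)c12 | intermediate
10 | methyl (2S,3S)-2-[4-(benzyloxy)-3-methoxyphenyl]-4-methoxy-6-(trifluoromethanesulfonyloxy)-2,3-dihydro-1-benzofuran-3-carboxylate (2,3-trans) | COc1cc(OS(=O)(=O)C(F)(F)F)cc2O[C@H](c3ccc(OCc4ccccc4)c(OC)c3)[C@@H](C(=O)OC)c12 | intermediate
11 | 3-(benzyloxy)-4-methoxybenzaldehyde | COc1ccc(C=O)cc1OCc1ccccc1 | starting material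
12 | rac-1-[3-(benzyloxy)-4-methoxyphenyl]prop-2-en-1-ol | COc1ccc(C(O)C=C)cc1OCc1ccccc1 | intermediate
13 | (S)-[3-(benzyloxy)-4-methoxyphenyl][(2R)-oxiran-2-yl]methanol (erythro) | COc1ccc([C@@H]([C@H]2CO2)O)cc1OCc1ccccc1 | intermediate
14 | (2R)-2-[(S)-[3-(benzyloxy)-4-methoxyphenyl](prop-2-yn-1-yloxy)methyl]oxirane | COc1ccc([C@@H]([C@H]2CO2)OCC#C)cc1OCc1ccccc1 | intermediate
15 | methyl (2S,3S)-2-[4-(benzyloxy)-3-methoxyphenyl]-6-{3-[(S)-[3-(benzyloxy)-4-methoxyphenyl][(2R)-oxiran-2-yl]methoxy]prop-1-yn-1-yl}-4-methoxy-2,3-dihydro-1-benzofuran-3-carboxylate | COc1cc(C#CCO[C@@H](c3ccc(OC)c(OCc4ccccc4)c3)[C@H]3CO3)cc2O[C@H](c3ccc(OCc4ccccc4)c(OC)c3)[C@@H](C(=O)OC)c12 | intermediate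
16 | methyl (2S,3S)-2-[4-(benzyloxy)-3-methoxyphenyl]-6-{[(4S,5R)-5-[3-(benzyloxy)-4-methoxyphenyl]-4-(hydroxymethyl)oxolan-3-ylidene]methyl}-4-methoxy-2,3-dihydro-1-benzofuran-3-carboxylate (oxolane aryl and CH2OH trans; alkene isomer mixture) | COc1ccc([C@@H]2OCC(=Cc3cc(OC)c4c(c3)O[C@H](c3ccc(OCc5ccccc5)c(OC)c3)[C@H]4C(=O)OC)[C@H]2CO)cc1OCc1ccccc1 | intermediate
17 | [(2S,3R)-2-[4-(benzyloxy)-3-methoxyphenyl]-6-{[(4S,5R)-5-[3-(benzyloxy)-4-methoxyphenyl]-4-(hydroxymethyl)oxolan-3-ylidene]methyl}-4-methoxy-2,3-dihydro-1-benzofuran-3-yl]methanol (alkene isomer mixture) | COc1ccc([C@@H]2OCC(=Cc3cc(OC)c4c(c3)O[C@H](c3ccc(OCc5ccccc5)c(OC)c3)[C@H]4CO)[C@H]2CO)cc1OCc1ccccc1 | intermediate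
18 | [(2S,3R)-6-{[(3S,4S,5R)-5-(3-hydroxy-4-methoxyphenyl)-4-(hydroxymethyl)oxolan-3-yl]methyl}-2-(4-hydroxy-3-methoxyphenyl)-4-methoxy-2,3-dihydro-1-benzofuran-3-yl]methanol (CNP0242386.1) | COc1ccc([C@@H]2OC[C@@H](Cc3cc(OC)c4c(c3)O[C@H](c3ccc(O)c(OC)c3)[C@H]4CO)[C@H]2CO)cc1O | target

Total step count: 11 steps.
Longest linear sequence: 8 steps (steps 1, 2, 3, 4, 8, 9, 10, 11, from compound 1); the second branch (steps 5, 6, 7) joins at step 8.

Steps most likely to fail

Step 4 (key step). What may go wrong: migration of the C2 aryl ring in place of ring A (leading towards an isoflavone), loss of the C3 substituent with a proton (dehydrogenation to the flavone), attack of the activated iodine reagent on the electron-rich benzyloxy ring, or acid-induced opening of the pyranone ring before oxidation, which would erode the C2 configuration. Fallback, still a ring contraction but by a carbene pathway, setting out from 6 and coming back at 10: the flavanone 6 is C-acylated at C3 at −78 °C (LiHMDS, CF3CO2CH2CF3, THF; the low temperature suppresses β-elimination of the ring oxygen) to the 3-trifluoroacetyl ketone F1. Detrifluoroacetylative diazo transfer (4-acetamidobenzenesulfonyl azide, Et3N, MeCN) then gives the 3-diazo ketone F2. Photochemical Wolff rearrangement of F2 in MeOH shifts ring A carbon C4a from the carbonyl carbon to the carbene carbon and traps the ketene as the methyl ester, expected as a mixture of 10 and its cis epimer F3. Catalytic DBU in CH2Cl2 should equilibrate this mixture to the trans ester 10.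

Step 11. What may go wrong: hydrogen addition from the wrong face of the exocyclic alkene (giving the epimer at the arylmethyl-bearing carbon), migration of the double bond into the oxolane ring, or hydrogenolysis of the allylic and benzylic C–O bonds of the two oxygen heterocycles. Fallback, setting out from 14 and 10 and coming back at 18, in which the last stereocentre is set by hydroboration and not by hydrogenation: ether 14 is cyclised with Cp2TiCl (Cp2TiCl2, Zn, THF) to the 4-methylidene oxolane F4. 9-BBN (two equivalents, the first bound at oxygen) adds to the alkene from the face opposite to the neighbouring CH2O group and gives the bis-boron adduct F5, with the boron-bearing CH2 cis to that group. B-alkyl Suzuki–Miyaura coupling of F5 with triflate 10 (PdCl2(dppf), K3PO4, THF–H2O, 50 °C) gives the saturated coupled ester F6. LiAlH4 reduction gives the dibenzyl diol F7, and hydrogenolysis of the benzyl ethers (H2, Pd/C) gives 18.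

Step 3. What may go wrong: insufficient or reversed facial selectivity in the aryl transfer, protodeboronation of the electron-rich boronic acid, or slow insertion of the 5-methoxychromone. Fallback, setting out from 4 and 5 and coming back at 6, by racemic addition and kinetic resolution: conjugate addition with an achiral catalyst (Pd(OCOCF3)2, 2,2'-bipyridine, aqueous ClCH2CH2Cl, 60 °C) gives the racemic flavanone F8. Noyori-type asymmetric transfer hydrogenation under kinetic-resolution conditions (RuCl[(R,R)-TsDPEN](p-cymene), HCO2H–Et3N, EtOAc, rt) is expected to reduce the (2R)-enantiomer to the cis-flavan-4-ol F9. The unreduced (2S)-flavanone 6 is then separated by chromatography.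

Further compounds
F1 | step 4 | (2S)-2-[4-(benzyloxy)-3-methoxyphenyl]-5-methoxy-4-oxo-3-(trifluoroacetyl)-3,4-dihydro-2H-chromen-7-yl trifluoromethanesulfonate (C3 epimers and enol form) | COc1cc(OS(=O)(=O)C(F)(F)F)cc2O[C@H](c3ccc(OCc4ccccc4)c(OC)c3)C(C(=O)C(F)(F)F)C(=O)c12
F2 | step 4 | (2R)-2-[4-(benzyloxy)-3-methoxyphenyl]-3-diazo-5-methoxy-4-oxo-3,4-dihydro-2H-chromen-7-yl trifluoromethanesulfonate | COc1cc(OS(=O)(=O)C(F)(F)F)cc2O[C@H](c3ccc(OCc4ccccc4)c(OC)c3)C(=[N+]=[N-])C(=O)c12
F3 | step 4 | methyl (2S,3R)-2-[4-(benzyloxy)-3-methoxyphenyl]-4-methoxy-6-(trifluoromethanesulfonyloxy)-2,3-dihydro-1-benzofuran-3-carboxylate (2,3-cis epimer of 10) | COc1cc(OS(=O)(=O)C(F)(F)F)cc2O[C@H](c3ccc(OCc4ccccc4)c(OC)c3)[C@H](C(=O)OC)c12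
F4 | step 11 | [(2R,3S)-2-[3-(benzyloxy)-4-methoxyphenyl]-4-methylideneoxolan-3-yl]methanol | COc1ccc([C@@H]2OCC(=C)[C@H]2CO)cc1OCc1ccccc1
F5 | step 11 | 9-{[(3S,4S,5R)-5-[3-(benzyloxy)-4-methoxyphenyl]-4-{[(9-borabicyclo[3.3.1]nonan-9-yl)oxy]methyl}oxolan-3-yl]methyl}-9-borabicyclo[3.3.1]nonane | COc1ccc([C@@H]2OC[C@@H](CB3C4CCCC3CCC4)[C@H]2COB2C3CCCC2CCC3)cc1OCc1ccccc1
F6 | step 11 | methyl (2S,3S)-2-[4-(benzyloxy)-3-methoxyphenyl]-6-{[(3S,4S,5R)-5-[3-(benzyloxy)-4-methoxyphenyl]-4-(hydroxymethyl)oxolan-3-yl]methyl}-4-methoxy-2,3-dihydro-1-benzofuran-3-carboxylate | COc1ccc([C@@H]2OC[C@@H](Cc3cc(OC)c4c(c3)O[C@H](c3ccc(OCc5ccccc5)c(OC)c3)[C@H]4C(=O)OC)[C@H]2CO)cc1OCc1ccccc1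
F7 | step 11 | [(2S,3R)-2-[4-(benzyloxy)-3-methoxyphenyl]-6-{[(3S,4S,5R)-5-[3-(benzyloxy)-4-methoxyphenyl]-4-(hydroxymethyl)oxolan-3-yl]methyl}-4-methoxy-2,3-dihydro-1-benzofuran-3-yl]methanol (dibenzyl ether of 18) | COc1ccc([C@@H]2OC[C@@H](Cc3cc(OC)c4c(c3)O[C@H](c3ccc(OCc5ccccc5)c(OC)c3)[C@H]4CO)[C@H]2CO)cc1OCc1ccccc1
F8 | step 3 | rac-2-[4-(benzyloxy)-3-methoxyphenyl]-5-methoxy-4-oxo-3,4-dihydro-2H-chromen-7-yl trifluoromethanesulfonate | COc1cc(OS(=O)(=O)C(F)(F)F)cc2OC(c3ccc(OCc4ccccc4)c(OC)c3)CC(=O)c12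
F9 | step 3 | (2R,4R)-2-[4-(benzyloxy)-3-methoxyphenyl]-4-hydroxy-5-methoxy-3,4-dihydro-2H-chromen-7-yl trifluoromethanesulfonate (2,4-cis) | COc1cc(OS(=O)(=O)C(F)(F)F)cc2O[C@@H](c3ccc(OCc4ccccc4)c(OC)c3)C[C@@H](O)c12
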